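One percent of the starting material charged is 0.200 mM, the unit in which product is counted below.

| setting | cedar | alpha | epsilon |
|---|---|---|---|
| starting material | 0.020 M | 0.020 M | 0.020 M |
| partner | 0.019 M | 0.0190 M | 0.0120 M |
| protic impurity | 9 mM | 6.00 mM | 6.00 mM |
| free catalyst | 1.2 mM | 1.2 mM | 1.2 mM |
| remark | run made earlier |  |  |
| time |  | 10 d | 10 d |

cedar run (percent of the starting material charged): time / h: product / % = 10.0: 9.4; 20.0: 15.7; 30.0: 25.3; 40.0: 33.7; 50.0: 43.8

(standard deviation of a reading: 1 percentage point)

- the analysis behind the earlier runs scatters by 1 percentage point, standard deviation
- no earlier run changes the charge of protic impurity; that part of a forecast is a guess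

- which of the two ends with the higher amount of product, in percent of the starting material charged ("neither" if they lie within 2 percentage points) (alpha / epsilon / neither)
- product at the end, in percent of the starting material charged, alpha
- product at the end, in percent of the starting material charged, epsilon

**What can the protic impurity cost alpha?** Its 6.00 mM against 0.020 M of starting material gives 30.0%. I call this the impurity toll, the share of the starting material destroyed if each impurity molecule takes one and the charge is spent.

**Why charge the toll to starting material and not to the catalyst?** In cedar the impurity stood at 7.50 times the catalyst charge, yet product still climbed to 43.8% at 50.0 h, so those readings show no dead catalyst. Whether impurity takes starting material or partner is a guess, because no earlier run changes its charge.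

**What ceiling follows?** In alpha, partner allows 95.0%, but the toll leaves 70.0%, so I take the second. In epsilon, partner allows 60.0%, below that 70.0%, so partner is the limiting reagent there.

**Is there time?** At the pace of the cedar readings, 70.0% takes 81.4 h, well inside 10 d.

**Must the impurity finish its work?** No. If it is slow against the coupling, alpha ends above 70.0%, and I have no reading of its rate. I still commit to 70.0% for alpha and 60.0% for epsilon, with alpha ahead by 10 percentage points.

The forecast, which differs from my reckoning for alpha, says alpha, with 93% for alpha and 58% for epsilon: “The end point should therefore be set by stoichiometry, not kinetics”.

The flasks give alpha as the higher, with 72.4% in alpha and 60.0% in epsilon.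

    partner + free catalyst → catalyst intermediate A (k = 0.00970 /M/s)
    starting material + catalyst intermediate A → catalyst intermediate B (k = 1.10 /M/s)
    catalyst intermediate B ⇌ catalyst intermediate C (K = 1.50, k = 1.60 × 10⁻⁴ /s)
    catalyst intermediate C → free catalyst + product (k = 1.60 × 10⁻⁴ /s)
    starting material + protic impurity → quenched substrate (k = 0.00110 /M/s)

The main reason alpha falls short of its partner share is the reaction of starting material with protic impurity: without that step, alpha gives 94.9% instead of 72.4%. Alpha ends with 0% of its starting material and 7.9% of its impurity left, so the toll shrinks to 27.6%, and the flask holds 27.6% of quenched substrate.

Take the neighbour of alpha charged with 0.0047 M of partner. Its partner share is 23.5%, and with the full toll 46.5% of the starting material stays unused. That flask ends with 23.5% of product and 46.5% of starting material.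

All runs come from a simulation with constants of no real substance; the scatter is artificial.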